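**Retrosynthetic overview**
1. C12–C13 is the last C–C bond. A chiral-phosphoric-acid-catalysed linear prenylboration of an (E)-α-methyl enal sets C12, and only desilylation follows.
2. C8–C9 comes from a vinylogous Mukaiyama aldol of the tiglaldehyde silyl dienol ether onto an α-quaternary epoxy aldehyde. This sets C8 and brings in C9–C12 with the E alkene in one step.
3. The oxirane is the only ring and is closed once, before both chain extensions. A primary-amine/chiral-phosphate epoxidation of an α-(silyloxymethyl) enal with H2O2 sets C6 and C7, the first stereocentres.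
4. C7–C20 comes from a new dienamine-type formal Morita–Baylis–Hillman hydroxymethylation of a linear dienal with formaldehyde.
5. C6=C7 comes from cross-metathesis of nerol (source of the 2Z alkene) with crotonaldehyde.

Assumption: positions C1–C16 and C20 follow the geranylgeraniol skeleton (C1 = allylic CH2OH at the Z alkene, C20 = CH2OH on oxirane carbon C7), and the catalyst antipodes quoted in steps 4, 6 and 9 are those expected by analogy with the closest model substrates, the mirror-image or pseudo-enantiomeric catalyst being equally available if the first assay shows the opposite sense.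

Abbreviations: TBS = tert-butyldimethylsilyl. TRIP = 3,3′-bis(2,4,6-triisopropylphenyl)-1,1′-binaphthyl-2,2′-diyl hydrogen phosphate.

**Step 1**
Reactants: 1 nerol, (2Z)-3,7-dimethylocta-2,6-dien-1-ol; 2 crotonaldehyde, (2E)-but-2-enal
Product: 3 (2E,6Z)-8-hydroxy-6-methylocta-2,6-dienal
Conditions: 2 (5 equiv), second-generation Hoveyda–Grubbs catalyst RuCl2(SIMes)(=CH-C6H4-2-OiPr) (3 mol %), CH2Cl2, 40 °C
Reagents that add atoms: none
Why: Olefin cross-metathesis in which the gem-dimethyl C6=C7 alkene of 1 acts as a terminal-alkene surrogate, the more hindered and allylically oxygenated 2Z alkene stays untouched, and the enal partner gives the E alkene; no stereocentre is formed.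

**Step 2**
Reactants: 3 (2E,6Z)-8-hydroxy-6-methylocta-2,6-dienal; 4 formaldehyde
Product: 6 (2E,6Z)-8-hydroxy-2-(hydroxymethyl)-6-methylocta-2,6-dienal, via deconjugated aldol adduct 5 (not isolated)
Conditions: 4 (37% aq, 3 equiv), DL-proline (30 mol %), imidazole (50 mol %), DMF, 4 °C → rt
Reagents that add atoms: none
Why: Proposed new method: a dienamine-mediated formal Morita–Baylis–Hillman hydroxymethylation of a β-alkyl enal that forms the C7–C20 bond, in which proline condenses with 3, γ-deprotonation at C5 gives the dienamine, the carboxylic acid hydrogen-bonds formaldehyde and steers it to the α-carbon C7 (enamine aldol), and imidazole shuttles the doubly activated α-H of 5 to C5 so that the alkene returns into conjugation as the thermodynamic E enal (chain trans to CHO), while the aqueous medium holds back loss of water and the α-branched product condenses only poorly with a secondary amine, which stops over-reaction; the closest known reaction type is the proline/imidazole aza-Morita–Baylis–Hillman-type Mannich reaction of β-substituted enals with imines, and to my knowledge formaldehyde has not been used as the electrophile.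

**Step 3**
Reactants: 6 (2E,6Z)-8-hydroxy-2-(hydroxymethyl)-6-methylocta-2,6-dienal
Product: 7 (2E,6Z)-8-[(TBS)oxy]-2-{[(TBS)oxy]methyl}-6-methylocta-2,6-dienal
Conditions: TBSCl (2.5 equiv), imidazole (5 equiv), CH2Cl2, 0 °C → rt
Reagents that add atoms: tert-butyldimethylsilyl chloride, CC(C)(C)[Si](C)(C)Cl
Why: Standard silyl ether formation masks both primary alcohols in one operation with a group that is a poor leaving group, so the enamine of step 4 cannot expel it; no stereocentre is formed.

**Step 4 (key step)**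
Reactants: 7 (2E,6Z)-8-[(TBS)oxy]-2-{[(TBS)oxy]methyl}-6-methylocta-2,6-dienal
Product: 8 (2R,3S)-2-{[(TBS)oxy]methyl}-3-[(3Z)-5-[(TBS)oxy]-3-methylpent-3-en-1-yl]oxirane-2-carbaldehyde
Conditions: 9-amino(9-deoxy)epiquinine (10 mol %), (R)-TRIP (20 mol %), 50% aq H2O2 (1.5 equiv), THF, 50 °C
Reagents that add atoms: hydrogen peroxide, OO
Why: Iminium–enamine (Weitz–Scheffer-type) epoxidation of an α-branched enal under primary-amine/chiral-phosphate ion-pair catalysis, in which only the electron-poor C6=C7 alkene accepts nucleophilic H2O2, the chiral ion pair exposes the Si face of C6, and the enamine closes onto the O–O bond faster than C6–C7 rotates, so C6 (S) and C7 (R in 8) are set together with the chain trans to CHO.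

**Step 5**
Reactants: 9 tiglaldehyde, (2E)-2-methylbut-2-enal
Product: 10 tert-butyl(dimethyl){[(1E)-2-methylbuta-1,3-dien-1-yl]oxy}silane
Conditions: TBSOTf (1.1 equiv), Et3N (1.5 equiv), Et2O, 0 °C → rt
Reagents that add atoms: tert-butyldimethylsilyl triflate, CC(C)(C)[Si](C)(C)OS(=O)(=O)C(F)(F)F
Why: Soft enolisation, in which Et3N removes a γ-proton from the O-silylated s-trans enal, gives the 1E silyloxy diene; no stereocentre is formed.

**Step 6**
Reactants: 8 epoxy aldehyde (name as in step 4); 10 tert-butyl(dimethyl){[(1E)-2-methylbuta-1,3-dien-1-yl]oxy}silane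
Product: 11 (2E,5S)-5-hydroxy-5-[(2S,3S)-2-{[(TBS)oxy]methyl}-3-[(3Z)-5-[(TBS)oxy]-3-methylpent-3-en-1-yl]oxiran-2-yl]-2-methylpent-2-enal
Conditions: 10 (2 equiv), preformed B-phenyl-1,3,2-oxazaborolidin-5-one from N-tosyl-D-tryptophan and PhBCl2 (50 mol %), iPrOH (1.2 equiv), EtCN, −78 °C
Reagents that add atoms: none
Why: Vinylogous Mukaiyama aldol reaction of an aldehyde-derived silyl dienol ether promoted by a tryptophan-derived oxazaborolidinone (Kalesse-type, metal-free chiral Lewis acid), in which boron binds the activated, non-enolisable aldehyde of 8, the indole shields its Re face, the unsubstituted γ-CH2 of 10 attacks the Si face in an open transition state to set C8 (S) under reagent control and deliver the E enal, and the less electrophilic conjugated aldehyde of 11 does not react again.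

**Step 7**
Reactants: 12 prenol, 3-methylbut-2-en-1-ol
Product: 13 methyl 3-methylbut-2-en-1-yl carbonate
Conditions: ClCO2Me (1.2 equiv), pyridine (1.5 equiv), CH2Cl2, 0 °C
Reagents that add atoms: methyl chloroformate, COC(=O)Cl
Why: Acylation of a primary allylic alcohol with a chloroformate; no stereocentre is formed.

**Step 8**
Reactants: 13 methyl 3-methylbut-2-en-1-yl carbonate
Product: 14 4,4,5,5-tetramethyl-2-(2-methylbut-3-en-2-yl)-1,3,2-dioxaborolane
Conditions: B2pin2 (1.1 equiv), CuCl (5 mol %), Xantphos (5 mol %), KOtBu (10 mol %), THF, 0 °C → rt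
Reagents that add atoms: bis(pinacolato)diboron, CC1(C)OB(OC1(C)C)B1OC(C)(C)C(C)(C)O1
Why: Copper-catalysed γ-selective (formal SN2′) boryl substitution of an allylic carbonate (Ito–Sawamura type), in which Cu–Bpin adds across the alkene with boron on the dimethyl-substituted carbon and β-elimination of the carbonate gives the tertiary allylboronate; no stereocentre is formed.

**Step 9**
Reactants: 11 hydroxy enal (name as in step 6); 14 4,4,5,5-tetramethyl-2-(2-methylbut-3-en-2-yl)-1,3,2-dioxaborolane
Product: 16 (1S,3E,5R)-1-[(2S,3S)-2-{[(TBS)oxy]methyl}-3-[(3Z)-5-[(TBS)oxy]-3-methylpent-3-en-1-yl]oxiran-2-yl]-4,8-dimethylnona-3,7-diene-1,5-diol, via pinacol borate ester 15 (not isolated)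
Conditions: 14 (1.5 equiv), (R)-TRIP (10 mol %), 4 Å MS, toluene, −30 → 0 °C; aq NaHCO3 work-up
Reagents that add atoms: none
Why: Chiral-phosphoric-acid-catalysed allylboration (Antilla-type) through a closed chair transition state, in which the acid protonates a pinacol oxygen and binds the formyl H, the CH2 terminus of tertiary boronate 14 adds to the Re face of the enal to set C12 (R), and allylic transposition gives the linear prenyl group with no E/Z issue because the new alkene carries two methyl groups.

**Step 10**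
Reactants: 16 bis-TBS diol (name as in step 9)
Product: 17 target, (1S,3E,5R)-1-[(2S,3S)-2-(hydroxymethyl)-3-[(3Z)-5-hydroxy-3-methylpent-3-en-1-yl]oxiran-2-yl]-4,8-dimethylnona-3,7-diene-1,5-diol
Conditions: TBAF (4 equiv), AcOH (4 equiv), THF, 0 °C → rt
Reagents that add atoms: none
Why: Fluoride-mediated cleavage of the two primary TBS ethers, buffered with acetic acid so that no free alkoxide triggers Payne rearrangement of the epoxy alcohols; no stereocentre is touched.

**Compound list**
1 | nerol, (2Z)-3,7-dimethylocta-2,6-dien-1-ol | CC(C)=CCC/C(C)=C\CO | starting material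
2 | crotonaldehyde, (2E)-but-2-enal | C/C=C/C=O | starting material
3 | (2E,6Z)-8-hydroxy-6-methylocta-2,6-dienal | O=C/C=C/CC/C(C)=C\CO | intermediate
4 | formaldehyde | C=O | starting material
5 | (3E,6Z)-8-hydroxy-2-(hydroxymethyl)-6-methylocta-3,6-dienal, racemic at C2, deconjugated aldol adduct | O=CC(CO)/C=C/C/C(C)=C\CO | intermediate
6 | (2E,6Z)-8-hydroxy-2-(hydroxymethyl)-6-methylocta-2,6-dienal | O=C/C(CO)=C/CC/C(C)=C\CO | intermediate
7 | (2E,6Z)-8-[(TBS)oxy]-2-{[(TBS)oxy]methyl}-6-methylocta-2,6-dienal | O=C/C(CO[Si](C)(C)C(C)(C)C)=C/CC/C(C)=C\CO[Si](C)(C)C(C)(C)C | intermediate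
8 | (2R,3S)-2-{[(TBS)oxy]methyl}-3-[(3Z)-5-[(TBS)oxy]-3-methylpent-3-en-1-yl]oxirane-2-carbaldehyde | O=C[C@]1(CO[Si](C)(C)C(C)(C)C)O[C@H]1CC/C(C)=C\CO[Si](C)(C)C(C)(C)C | intermediate
9 | tiglaldehyde, (2E)-2-methylbut-2-enal | C/C=C(\C)C=O | starting material
10 | tert-butyl(dimethyl){[(1E)-2-methylbuta-1,3-dien-1-yl]oxy}silane | C=C/C(C)=C/O[Si](C)(C)C(C)(C)C | intermediate
11 | (2E,5S)-5-hydroxy-5-[(2S,3S)-2-{[(TBS)oxy]methyl}-3-[(3Z)-5-[(TBS)oxy]-3-methylpent-3-en-1-yl]oxiran-2-yl]-2-methylpent-2-enal | O=C/C(C)=C/C[C@H](O)[C@]1(CO[Si](C)(C)C(C)(C)C)O[C@H]1CC/C(C)=C\CO[Si](C)(C)C(C)(C)C | intermediate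
12 | prenol, 3-methylbut-2-en-1-ol | CC(C)=CCO | starting material
13 | methyl 3-methylbut-2-en-1-yl carbonate | CC(C)=CCOC(=O)OC | intermediate
14 | 4,4,5,5-tetramethyl-2-(2-methylbut-3-en-2-yl)-1,3,2-dioxaborolane | C=CC(C)(C)B1OC(C)(C)C(C)(C)O1 | intermediate
15 | pinacol borate ester of 16 at the C12 oxygen (12R) | CC(C)=CC[C@@H](OB2OC(C)(C)C(C)(C)O2)/C(C)=C/C[C@H](O)[C@]1(CO[Si](C)(C)C(C)(C)C)O[C@H]1CC/C(C)=C\CO[Si](C)(C)C(C)(C)C | intermediate
16 | (1S,3E,5R)-1-[(2S,3S)-2-{[(TBS)oxy]methyl}-3-[(3Z)-5-[(TBS)oxy]-3-methylpent-3-en-1-yl]oxiran-2-yl]-4,8-dimethylnona-3,7-diene-1,5-diol | CC(C)=CC[C@@H](O)/C(C)=C/C[C@H](O)[C@]1(CO[Si](C)(C)C(C)(C)C)O[C@H]1CC/C(C)=C\CO[Si](C)(C)C(C)(C)C | intermediate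
17 | (1S,3E,5R)-1-[(2S,3S)-2-(hydroxymethyl)-3-[(3Z)-5-hydroxy-3-methylpent-3-en-1-yl]oxiran-2-yl]-4,8-dimethylnona-3,7-diene-1,5-diol | CC(C)=CC[C@@H](O)/C(C)=C/C[C@H](O)[C@]1(CO)O[C@H]1CC/C(C)=C\CO | target

**Step count**
Total: 10 steps.
Longest linear sequence: 7 steps from nerol (steps 1, 2, 3, 4, 6, 9, 10).

**Three steps most likely to fail**

*Step 2 (the new step).*
- Risks: loss of water from 5 or 6 to a 2-methylene dienal that dimerises, proline-catalysed self-condensation of 3, and γ-attack.
- The fallback uses known chemistry, sets out from 3 and comes back at 6. Compound 3 is α-iodinated with I2, DMAP and K2CO3 in THF–H2O, a method established for acyclic enals. This gives (2Z,6Z)-8-hydroxy-2-iodo-6-methylocta-2,6-dienal F1. A Stille coupling of F1 with (tributylstannyl)methanol [Pd(PPh3)4, dioxane, 80 °C] then installs the CH2OH group with retention of alkene geometry and gives 6.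
- Cost: one extra step.

*Step 6.*
- Risks: the aldehyde is α-quaternary and hindered, the Lewis acid may open the oxirane, and the promoter must dominate an ill-defined substrate bias.
- The fallback sets out from 8 and comes back at 11. Compound 8 is treated with boronate 14 and (S)-TRIP (toluene, −30 °C). This is a mild, closed-transition-state allylboration, a reaction class for which reagent control over 2,3-epoxy aldehydes is established. It gives the C8 pinacol borate ester F2 and, after aqueous work-up, the 8-prenyl epoxy alcohol F3.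
- SeO2 (cat.)/tBuOOH in CH2Cl2 then oxidises the E methyl group of the new gem-dimethyl alkene, with the same site selectivity as for geranyl derivatives. The product is a mixture of 11 and the primary allylic alcohol F4, and MnO2 converts F4 into 11.
- Cost: two extra steps.

*Step 9.*
- Risks: the tertiary boronate may react sluggishly, and the extra α-methyl groups may erode the enantioselectivity.
- The fallback sets out from 11 and comes back at 16. Commercial allylboronic acid pinacol ester and (R)-TRIP (toluene, −30 °C), the parent case of this reaction, give the C12 pinacol borate ester F5. After work-up this becomes the terminal-alkene diol F6.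
- Cross-metathesis of F6 with excess 2-methylbut-2-ene [second-generation Grubbs catalyst RuCl2(SIMes)(PCy3)(=CHPh), CH2Cl2, 40 °C] converts the vinyl group into the prenyl group and gives 16.
- Cost: one extra step in the linear sequence, while steps 7 and 8 fall away.

**Further compounds**
F1 | step 2 | (2Z,6Z)-8-hydroxy-2-iodo-6-methylocta-2,6-dienal | O=C/C(I)=C/CC/C(C)=C\CO
F2 | step 6 | C8 pinacol borate ester: 2-{[(1S)-1-[(2S,3S)-2-{[(TBS)oxy]methyl}-3-[(3Z)-5-[(TBS)oxy]-3-methylpent-3-en-1-yl]oxiran-2-yl]-4-methylpent-3-en-1-yl]oxy}-4,4,5,5-tetramethyl-1,3,2-dioxaborolane | CC(C)=CC[C@H](OB2OC(C)(C)C(C)(C)O2)[C@]1(CO[Si](C)(C)C(C)(C)C)O[C@H]1CC/C(C)=C\CO[Si](C)(C)C(C)(C)C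
F3 | step 6 | 8-prenyl epoxy alcohol: (1S)-1-[(2S,3S)-2-{[(TBS)oxy]methyl}-3-[(3Z)-5-[(TBS)oxy]-3-methylpent-3-en-1-yl]oxiran-2-yl]-4-methylpent-3-en-1-ol | CC(C)=CC[C@H](O)[C@]1(CO[Si](C)(C)C(C)(C)C)O[C@H]1CC/C(C)=C\CO[Si](C)(C)C(C)(C)C
F4 | step 6 | primary allylic alcohol: (2E,5S)-5-[(2S,3S)-2-{[(TBS)oxy]methyl}-3-[(3Z)-5-[(TBS)oxy]-3-methylpent-3-en-1-yl]oxiran-2-yl]-2-methylpent-2-ene-1,5-diol | OC/C(C)=C/C[C@H](O)[C@]1(CO[Si](C)(C)C(C)(C)C)O[C@H]1CC/C(C)=C\CO[Si](C)(C)C(C)(C)C
F5 | step 9 | C12 pinacol borate ester of F6 (12R) | C=CC[C@@H](OB2OC(C)(C)C(C)(C)O2)/C(C)=C/C[C@H](O)[C@]1(CO[Si](C)(C)C(C)(C)C)O[C@H]1CC/C(C)=C\CO[Si](C)(C)C(C)(C)C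
F6 | step 9 | terminal-alkene diol: (1S,3E,5R)-1-[(2S,3S)-2-{[(TBS)oxy]methyl}-3-[(3Z)-5-[(TBS)oxy]-3-methylpent-3-en-1-yl]oxiran-2-yl]-4-methylocta-3,7-diene-1,5-diol | C=CC[C@@H](O)/C(C)=C/C[C@H](O)[C@]1(CO[Si](C)(C)C(C)(C)C)O[C@H]1CC/C(C)=C\CO[Si](C)(C)C(C)(C)C
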